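## Analysis of the target

The target 27 (CNP0304846.1) is a guaiane: a cyclopentane fused through C1 and C5 to a cycloheptane, with methyl groups on C4 and C10 and an isopropyl group on C7 (guaiane numbering is used throughout). The five-membered ring carries a 3,4-epoxide, C10 a tertiary hydroxyl, and the secondary oxygen on C8 a 3,4-dimethoxybenzoate. There are seven stereocentres (C1, C3, C4, C5, C7, C8, C10). The ring fusion is trans (H1 α, H5 β). The C7 isopropyl group, O8 and O10 lie on the β face, so O8 and O10 form a cis-1,3-diol and O8 is cis to isopropyl; H7, H8, the C10 methyl group and the epoxide oxygen are α. The sensitive functions are the trisubstituted epoxide (acid), the tertiary alcohol 1,3 to the ester (dehydration, acyl migration) and the electron-rich aryl ester. The difficulty is a seven-membered ring with four stereocentres, one of them a quaternary carbinol next to the ring fusion, together with the trans fusion and an epoxide face that no polar group directs. The strategy rests on one feature: C10 (methyl and oxygen) is bonded to the ring-fusion methine C1, and C8, two atoms on, is also oxygenated. C8–C9–C10 is therefore a 1,3-dioxygenated three-carbon unit between C7 and C1, and C7–C6–C5–C1 is a four-carbon chain that shares C5–C1 with the five-membered ring.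

## Retrosynthetic reasoning

27 from 26. The O–benzyl bond at C10 is cut last. The tertiary oxygen must stay an ether until the C3 alcohol has been dehydrated, because a free tertiary alcohol would eliminate first and could also take over the acyl group from O8. The forward step is an oxidative debenzylation that leaves the epoxide and the ester alone.

26 from 25. Both C–O bonds of the epoxide are cut, leading to the C3=C4 alkene. It is the only alkene in 25, so only the face of attack (α) has to be controlled.

25 from 23 from 22. The C3=C4 bond is traced back to a 3β-hydroxyl with a cis hydrogen on C4. The C3 oxygen and the C4 stereocentre are relics of the cyclopentenone; they carry the chirality into the key step and are erased here. The forward steps are desilylation and a thermal syn elimination.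

22 from 21. The ester C–O bond is cut. Acylation comes after all hydride and hydrogenation steps, and at a stage where O8 is the only free hydroxyl.

21 from 20. The C5–H and C6–H bonds are cut to give the C5=C6 alkene. This alkene is what the annulation leaves behind, and the homoallylic 8β-hydroxyl lies on the face from which H5 must be delivered, so a directed hydrogenation can set the trans fusion.

20 from 19 from 18. The C8 carbinol goes back to ketone 19 and this to methyl enol ether 18. The reduction must deliver hydride from the α face; the hydrolysis must not move the β,γ-double bond or touch C7.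

18 from 9 and 16 (key disconnection). C7–C8 and C1–C10 are cut. These two bonds separate the dioxygenated three-carbon unit from the four-carbon chain. The cut gives a 1-alkenylcyclopentene (9) and an alkoxy(alkenyl)carbene complex (16) that already holds both oxygens. The forward step must transfer the carbene to C6=C7, and the cis-divinylcyclopropane 17 must then rearrange; this closes the ring and sets C1, C7 and C10.

16 from 14 and 15, and 14 from 10 and 11. The enol ether C–O bond is cut to the alkynyl carbene complex 14 and 4-methoxybenzyl alcohol (15). Complex 14 is assembled from propyne (10) and chromium hexacarbonyl (11).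

9 from 6 and 8, back to 1 and 7. The C5–C6 bond between the two alkenes is cut (cross-coupling of enol triflate 6 with alkenylboronate 8, the latter from alkyne 7). Triflate 6 comes from ketone 4, whose C3 oxygen is introduced enantioselectively at the β-carbon of enone 1.

## Alternatives that were turned down

Alternative 1: The C3=C4 bond is cut, so the cyclopentene is the last ring to form. Low-valent titanium (TiCl3, Zn–Cu) would couple an aldehyde carbon (C3) with a methyl ketone carbon (C4) held on a complete cycloheptane and give guai-3-ene-8,10-diol acetonide A1. In its favour, carbonyl coupling to a five-membered trisubstituted alkene is well precedented, the alkene appears exactly where the epoxide is needed with no regiochemical question, and the acetonide masks the tertiary hydroxyl. On precedent for the key step and on the way C3=C4 is reached, this plan is stronger than the chosen one. Against it, the step creates no stereocentre and no part of the seven-membered ring: C1, C5, C7, C8 and C10 must all be in place beforehand, so the hard part of the target is only moved backwards into a long linear sequence. In its place the chosen plan offers convergence, and the ring plus three stereocentres in one step.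

Alternative 2: C1–C5, C2–C3 and C3–C4 are cut together, which opens both rings and removes C3 as CO. [Rh(CO)2Cl]2 under CO would join the distal allene double bond, the alkyne and CO (allenic Pauson–Khand reaction) to the bicyclic dienone A2. In its favour, both rings form in one catalytic step from an open chain that holds only the C7 and C8 stereocentres; in ring-forming power and in the use of a catalytic metal it is stronger than the chosen plan. Against it, A2 is flat where the target is not: C1, C4, C5 and C10 are sp2. The tertiary alcohol at C10 and the trans ring fusion would have to be set afterwards on a cross-conjugated dienone with no nearby control element, and the C3 carbonyl would have to be removed again to regain C3=C4. The chosen plan sets C1, C7 and C10 in the ring-forming step and enters with C3 and C4 at the right oxidation level; the price is stoichiometric chromium.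

Alternative 3: C1–C5, C6–C7 and the C10–O bond are cut. (tBu2(2-biphenyl)P)Au(NCMe)SbF6 would activate the alkyne; the alkene attacks through C1, the ketone oxygen captures the cation at C10, and the alkenylgold carbon closes onto the oxocarbenium carbon C7, giving the 7,10-oxa-bridged guai-5-ene A3. In its favour, two C–C bonds and the C10–O bond form in one catalytic step, C1 and C10 are related through the alkene geometry, and the C5=C6 alkene is the same as in 18. This is the alternative with the best ring-forming step economy, and its cascade type is established. Against it, C7 emerges as a fully substituted ether carbon with the bridging oxygen on the β face, the face the isopropyl group must take in the target. The C7–O bond would have to be replaced by C7–H with inversion at a tertiary allylic centre, which means passing through an allyl cation with regiochemical and facial ambiguity. The open-chain substrate also needs three stereocentres and a geometrically pure trisubstituted alkene. The chosen plan places H7 directly through the alkene geometry of 9.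

Key step: step 8

Remark: α/β refer to the usual guaiane drawing (H5, the C7 isopropyl group, O8 and O10 are β); it is assumed that the (R,R) ligand of step 1 gives the (3S) boronate (otherwise its antipode is used) and that the chromium carbene engages diene 9 through its s-cis form, so that the C4 methyl group sends the three-carbon unit to the β face.

## Route

Step 1
Reactants: 1 2-methylcyclopent-2-en-1-one
Product: 3 (2R,3S)-3-hydroxy-2-methylcyclopentan-1-one, via pinacol boronate 2 (not isolated)
Conditions: B2pin2, CuCl (cat.), NaOtBu (cat.), (R,R)-2,3-bis(tert-butylmethylphosphino)quinoxaline (cat.), MeOH, THF, rt; then NaBO3·4H2O, THF/H2O, rt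
Reagents that add atoms: sodium perborate, [Na+].[O-]OB=O
Why: Copper-catalysed asymmetric conjugate borylation of the enone (the chiral bisphosphine–copper boryl species sets C3) followed by oxidation of the C–B bond with retention; the epimerisable C2 centre is expected to settle trans to the C3 substituent in the alkoxide/methanol medium.

Step 2
Reactants: 3 (2R,3S)-3-hydroxy-2-methylcyclopentan-1-one
Product: 4 (2R,3S)-3-(tert-butyldimethylsilyloxy)-2-methylcyclopentan-1-one
Conditions: TBSCl, imidazole, DMF, rt; chromatographic removal of any cis isomer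
Reagents that add atoms: tert-butyldimethylsilyl chloride, CC(C)(C)[Si](C)(C)Cl
Why: Silylation of the secondary alcohol under neutral conditions; no stereocentre is touched and β-elimination is avoided.

Step 3
Reactants: 4 (2R,3S)-3-(tert-butyldimethylsilyloxy)-2-methylcyclopentan-1-one
Product: 6 (4S,5R)-4-(tert-butyldimethylsilyloxy)-5-methylcyclopent-1-en-1-yl trifluoromethanesulfonate, via lithium enolate 5 (not isolated)
Conditions: LiN(i-Pr)2, THF, −78 °C; then PhNTf2, −78 → 0 °C
Reagents that add atoms: N-phenylbis(trifluoromethanesulfonimide), O=S(=O)(N(c1ccccc1)S(=O)(=O)C(F)(F)F)C(F)(F)F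
Why: Kinetic deprotonation by the hindered amide at the unsubstituted methylene (not at the methyl-bearing carbon, so that centre is kept) and O-triflation of the enolate.

Step 4
Reactants: 7 3-methylbut-1-yne
Product: 8 4,4,5,5-tetramethyl-2-[(E)-3-methylbut-1-enyl]-1,3,2-dioxaborolane
Conditions: pinacolborane, Cp2Zr(H)Cl (cat.), Et3N (cat.), neat, sealed tube, 60 °C
Reagents that add atoms: pinacolborane, [H]B1OC(C)(C)C(C)(C)O1
Why: Zirconium hydride-catalysed syn hydroboration of the terminal alkyne places boron on the terminal carbon and should give the E alkenylboronate only.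

Step 5
Reactants: 6 (4S,5R)-4-(tert-butyldimethylsilyloxy)-5-methylcyclopent-1-en-1-yl trifluoromethanesulfonate; 8 4,4,5,5-tetramethyl-2-[(E)-3-methylbut-1-enyl]-1,3,2-dioxaborolane
Product: 9 tert-butyldimethyl{[(1S,2S)-2-methyl-3-[(E)-3-methylbut-1-enyl]cyclopent-3-en-1-yl]oxy}silane
Conditions: Pd(PPh3)4 (cat.), K3PO4, dioxane/H2O, 60 °C
Reagents that add atoms: none
Why: Suzuki coupling of an alkenyl triflate with an alkenylboronate at zerovalent palladium; both alkene geometries are retained, so the E diene should result with the silyl ether and both stereocentres untouched.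

Step 6
Reactants: 10 propyne; 11 chromium hexacarbonyl
Product: 14 pentacarbonyl[methoxy(prop-1-ynyl)carbene]chromium, via prop-1-ynyllithium 12 (not isolated), via lithium acyl chromate 13 (not isolated)
Conditions: n-BuLi, THF, −78 °C; Cr(CO)6, THF, −78 → 0 °C; then Me3OBF4, CH2Cl2, −20 → 0 °C
Reagents that add atoms: trimethyloxonium tetrafluoroborate, C[O+](C)C.F[B-](F)(F)F
Why: Fischer carbene synthesis: the acetylide adds to a carbonyl ligand to give the acyl chromate, which the oxonium salt methylates on oxygen.

Step 7
Reactants: 14 pentacarbonyl[methoxy(prop-1-ynyl)carbene]chromium; 15 4-methoxybenzyl alcohol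
Product: 16 pentacarbonyl{methoxy[(E)-2-(4-methoxybenzyloxy)prop-1-enyl]carbene}chromium
Conditions: NaH (10 mol%), THF, −40 → 0 °C
Reagents that add atoms: none
Why: Michael addition of the alkoxide to the electron-poor triple bond of the alkynyl carbene complex, a known route to β-alkoxyalkenyl carbene complexes; protonation of the allenyl chromate should give the E isomer, ether oxygen trans and methyl cis to the carbene carbon.

Step 8
Reactants: 9 tert-butyldimethyl{[(1S,2S)-2-methyl-3-[(E)-3-methylbut-1-enyl]cyclopent-3-en-1-yl]oxy}silane; 16 pentacarbonyl{methoxy[(E)-2-(4-methoxybenzyloxy)prop-1-enyl]carbene}chromium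
Product: 18 (1αH,4βH,7αH)-3β-(tert-butyldimethylsilyloxy)-8-methoxy-10β-(4-methoxybenzyloxy)guaia-5,8-diene, via cis-divinylcyclopropane 17 (not isolated)
Conditions: THF (degassed), 90 °C, sealed tube, Ar; 9 in excess
Reagents that add atoms: none
Why: Proposed new method: heating releases one CO ligand from 16, the vacant site binds the diene, and carbene transfer to the acyclic C6=C7 bond through a chromacyclobutane gives cyclopropane 17, whose cis-divinyl arrangement then undergoes a strain-driven [3,3] (Cope) shift that forms C1–C10 and breaks C6–C8. The closest known reaction type is the cyclopropanation–Cope (4+3) annulation of alkoxy(alkenyl)carbene complexes of chromium and molybdenum with 1,3-dienes, which has not been shown for a push–pull β-alkoxy-β-methyl alkenyl group. The seven-membered ring closes by sigmatropic bond formation between the two alkene termini (C1 of the cyclopentene, C10 of the enol ether) in a boat transition state, leaving C5=C6 and the C8=C9 methyl enol ether. C7 is set in the cyclopropanation: the E geometry of C6=C7 keeps isopropyl trans to the cyclopentenyl arm, and the metal carbene is expected to engage the s-cis diene on the face opposite the C4 methyl group. C1 and C10 are set in the boat: the inward H1 and the inward C10 methyl group (cis to the carbene carbon in 16) end on the face of H7, so the C10 ether oxygen and the isopropyl group end on the opposite, β face. The step needs site selectivity for C6=C7 over the ring alkene (attack there would make a quaternary cyclopropane carbon), cyclopropanation rather than [4+2] addition to the alkenyl carbene (its donor-substituted alkene is a poor dienophile), cis placement of the two alkenyl arms, and retention of the E geometry of C9=C10.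

Step 9
Reactants: 18 (1αH,4βH,7αH)-3β-(tert-butyldimethylsilyloxy)-8-methoxy-10β-(4-methoxybenzyloxy)guaia-5,8-diene
Product: 19 (1αH,4βH,7αH)-3β-(tert-butyldimethylsilyloxy)-10β-(4-methoxybenzyloxy)guai-5-en-8-one
Conditions: oxalic acid (0.1 M aq.), THF, 0 °C
Reagents that add atoms: water, O
Why: Acid hydrolysis of the methyl enol ether (protonation at C9, hydration of the oxocarbenium ion, loss of methanol); dilute acid at 0 °C is chosen so that the silyl ether, the tertiary benzyl-type ether, the β,γ-alkene and the C7 centre should stay untouched.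

Step 10
Reactants: 19 (1αH,4βH,7αH)-3β-(tert-butyldimethylsilyloxy)-10β-(4-methoxybenzyloxy)guai-5-en-8-one
Product: 20 (1αH,4βH,7αH)-3β-(tert-butyldimethylsilyloxy)-10β-(4-methoxybenzyloxy)guai-5-en-8β-ol
Conditions: LiBH(s-Bu)3, THF, −78 °C; then H2O
Reagents that add atoms: none
Why: Ketone reduction by a bulky trialkylborohydride; hydride is expected to enter from the α face, away from the C7 isopropyl group and the pseudoaxial C10 ether oxygen, giving the 8β alcohol cis to both, and the low temperature should prevent enolisation toward C7.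

Step 11
Reactants: 20 (1αH,4βH,7αH)-3β-(tert-butyldimethylsilyloxy)-10β-(4-methoxybenzyloxy)guai-5-en-8β-ol
Product: 21 (1αH,4βH,5βH,7αH)-3β-(tert-butyldimethylsilyloxy)-10β-(4-methoxybenzyloxy)guaian-8β-ol
Conditions: [Ir(cod)(PCy3)(py)]PF6 (cat.), H2 (1 atm), CH2Cl2, 0 °C → rt
Reagents that add atoms: none
Why: Hydroxyl-directed hydrogenation: the cationic iridium catalyst binds the homoallylic 8β hydroxyl and delivers hydrogen to the β face of C5=C6, which is also the face away from the C4 methyl group, so H5 becomes β and the ring fusion trans.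

Step 12
Reactants: 21 (1αH,4βH,5βH,7αH)-3β-(tert-butyldimethylsilyloxy)-10β-(4-methoxybenzyloxy)guaian-8β-ol
Product: 22 (1αH,4βH,5βH,7αH)-3β-(tert-butyldimethylsilyloxy)-10β-(4-methoxybenzyloxy)guaian-8β-yl 3,4-dimethoxybenzoate
Conditions: 3,4-dimethoxybenzoyl chloride, Et3N, DMAP (cat.), CH2Cl2, rt
Reagents that add atoms: 3,4-dimethoxybenzoyl chloride, COc1ccc(C(Cl)=O)cc1OC
Why: DMAP-catalysed acyl transfer to the only free hydroxyl; the C8–O bond is not broken, so its configuration is kept.

Step 13
Reactants: 22 (1αH,4βH,5βH,7αH)-3β-(tert-butyldimethylsilyloxy)-10β-(4-methoxybenzyloxy)guaian-8β-yl 3,4-dimethoxybenzoate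
Product: 23 (1αH,4βH,5βH,7αH)-3β-hydroxy-10β-(4-methoxybenzyloxy)guaian-8β-yl 3,4-dimethoxybenzoate
Conditions: Bu4NF, THF, rt
Reagents that add atoms: none
Why: Fluoride cleaves the Si–O bond; the aryl ester, the benzyl-type ether and all stereocentres should be stable.

Step 14
Reactants: 23 (1αH,4βH,5βH,7αH)-3β-hydroxy-10β-(4-methoxybenzyloxy)guaian-8β-yl 3,4-dimethoxybenzoate
Product: 25 (1αH,5βH,7αH)-10β-(4-methoxybenzyloxy)guai-3-en-8β-yl 3,4-dimethoxybenzoate, via sulfamate ester 24 (not isolated)
Conditions: methyl N-(triethylammoniosulfonyl)carbamate (inner salt), toluene, rt → 80 °C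
Reagents that add atoms: none
Why: Burgess dehydration: the secondary alcohol forms a sulfamate ester that loses the elements of water by thermal syn elimination; H4 is cis to the C3 oxygen and tertiary, so the trisubstituted C3=C4 alkene is expected, and the C10 oxygen, still an ether, cannot take part.

Step 15
Reactants: 25 (1αH,5βH,7αH)-10β-(4-methoxybenzyloxy)guai-3-en-8β-yl 3,4-dimethoxybenzoate
Product: 26 (1αH,5βH,7αH)-3α,4α-epoxy-10β-(4-methoxybenzyloxy)guaian-8β-yl 3,4-dimethoxybenzoate
Conditions: 3-chloroperoxybenzoic acid, NaHCO3, CH2Cl2, 0 °C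
Reagents that add atoms: 3-chloroperoxybenzoic acid, OOC(=O)c1cccc(Cl)c1
Why: Prilezhaev epoxidation of the only alkene; the trans fusion locks the cyclopentene envelope with C1 folded to the α face and the allylic H5 and one H2 pseudoaxial on the β face, so the peracid is expected to add from the α face, anti to these C–H bonds, giving the 3α,4α-epoxide.

Step 16
Reactants: 26 (1αH,5βH,7αH)-3α,4α-epoxy-10β-(4-methoxybenzyloxy)guaian-8β-yl 3,4-dimethoxybenzoate
Product: 27 (1R,3R,4S,5S,7R,8R,10S)-3,4-epoxy-10-hydroxyguaian-8-yl 3,4-dimethoxybenzoate (3α,4α-epoxide; 1αH,5βH,7αH; 8β-ester; 10β-hydroxyl)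
Conditions: DDQ, CH2Cl2/pH 7 phosphate buffer, 0 °C → rt
Reagents that add atoms: none
Why: Oxidative cleavage of the 4-methoxybenzyl ether (benzylic hydride abstraction, hydrolysis of the hemiacetal) under buffered conditions that should spare the epoxide; the dimethoxybenzoate has no benzylic C–H and should not react.

## Compound list

1 | 2-methylcyclopent-2-en-1-one | CC1=CCCC1=O | starting material
2 | (2R,3S)-2-methyl-3-(4,4,5,5-tetramethyl-1,3,2-dioxaborolan-2-yl)cyclopentan-1-one | O=C1CC[C@H](B2OC(C)(C)C(C)(C)O2)[C@H]1C | intermediate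
3 | (2R,3S)-3-hydroxy-2-methylcyclopentan-1-one | O=C1CC[C@H](O)[C@H]1C | intermediate
4 | (2R,3S)-3-(tert-butyldimethylsilyloxy)-2-methylcyclopentan-1-one | O=C1CC[C@H](O[Si](C)(C)C(C)(C)C)[C@H]1C | intermediate
5 | lithium (4S,5R)-4-(tert-butyldimethylsilyloxy)-5-methylcyclopent-1-en-1-olate | [Li]OC1=CC[C@H](O[Si](C)(C)C(C)(C)C)[C@H]1C | intermediate
6 | (4S,5R)-4-(tert-butyldimethylsilyloxy)-5-methylcyclopent-1-en-1-yl trifluoromethanesulfonate | O=S(=O)(OC1=CC[C@H](O[Si](C)(C)C(C)(C)C)[C@H]1C)C(F)(F)F | intermediate
7 | 3-methylbut-1-yne | CC(C)C#C | starting material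
8 | 4,4,5,5-tetramethyl-2-[(E)-3-methylbut-1-enyl]-1,3,2-dioxaborolane | CC(C)/C=C/B1OC(C)(C)C(C)(C)O1 | intermediate
9 | tert-butyldimethyl{[(1S,2S)-2-methyl-3-[(E)-3-methylbut-1-enyl]cyclopent-3-en-1-yl]oxy}silane | CC(C)/C=C/C1=CC[C@H](O[Si](C)(C)C(C)(C)C)[C@H]1C | intermediate
10 | propyne | CC#C | starting material
11 | chromium hexacarbonyl | O=C=[Cr](=C=O)(=C=O)(=C=O)(=C=O)=C=O | starting material
12 | prop-1-ynyllithium | [Li]C#CC | intermediate
13 | lithium pentacarbonyl(but-2-ynoyl)chromate | [Li+].[O-]C(C#CC)=[Cr](=C=O)(=C=O)(=C=O)(=C=O)=C=O | intermediate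
14 | pentacarbonyl[methoxy(prop-1-ynyl)carbene]chromium | COC(C#CC)=[Cr](=C=O)(=C=O)(=C=O)(=C=O)=C=O | intermediate
15 | 4-methoxybenzyl alcohol | COc1ccc(CO)cc1 | starting material
16 | pentacarbonyl{methoxy[(E)-2-(4-methoxybenzyloxy)prop-1-enyl]carbene}chromium | COC(/C=C(\C)OCc1ccc(OC)cc1)=[Cr](=C=O)(=C=O)(=C=O)(=C=O)=C=O | intermediate
17 | 1-[(4S,5S)-4-(tert-butyldimethylsilyloxy)-5-methylcyclopent-1-en-1-yl]-3-isopropyl-2-methoxy-2-[(E)-2-(4-methoxybenzyloxy)prop-1-enyl]cyclopropane (the two alkenyl groups cis; isopropyl trans to both and cis to methoxy) | CC(C)[C@H]1[C@H](C2=CC[C@H](O[Si](C)(C)C(C)(C)C)[C@H]2C)[C@]1(OC)/C=C(\C)OCc1ccc(OC)cc1 | intermediate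
18 | (1αH,4βH,7αH)-3β-(tert-butyldimethylsilyloxy)-8-methoxy-10β-(4-methoxybenzyloxy)guaia-5,8-diene | COC1=C[C@](C)(OCc3ccc(OC)cc3)[C@@H]2C[C@H](O[Si](C)(C)C(C)(C)C)[C@@H](C)C2=C[C@@H]1C(C)C | intermediate
19 | (1αH,4βH,7αH)-3β-(tert-butyldimethylsilyloxy)-10β-(4-methoxybenzyloxy)guai-5-en-8-one | O=C1C[C@](C)(OCc3ccc(OC)cc3)[C@@H]2C[C@H](O[Si](C)(C)C(C)(C)C)[C@@H](C)C2=C[C@@H]1C(C)C | intermediate
20 | (1αH,4βH,7αH)-3β-(tert-butyldimethylsilyloxy)-10β-(4-methoxybenzyloxy)guai-5-en-8β-ol | O[C@@H]1C[C@](C)(OCc3ccc(OC)cc3)[C@@H]2C[C@H](O[Si](C)(C)C(C)(C)C)[C@@H](C)C2=C[C@@H]1C(C)C | intermediate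
21 | (1αH,4βH,5βH,7αH)-3β-(tert-butyldimethylsilyloxy)-10β-(4-methoxybenzyloxy)guaian-8β-ol | O[C@@H]1C[C@](C)(OCc3ccc(OC)cc3)[C@@H]2C[C@H](O[Si](C)(C)C(C)(C)C)[C@@H](C)[C@H]2C[C@@H]1C(C)C | intermediate
22 | (1αH,4βH,5βH,7αH)-3β-(tert-butyldimethylsilyloxy)-10β-(4-methoxybenzyloxy)guaian-8β-yl 3,4-dimethoxybenzoate | COc1ccc(C(=O)O[C@@H]2C[C@](C)(OCc5ccc(OC)cc5)[C@@H]3C[C@H](O[Si](C)(C)C(C)(C)C)[C@@H](C)[C@H]3C[C@@H]2C(C)C)cc1OC | intermediate
23 | (1αH,4βH,5βH,7αH)-3β-hydroxy-10β-(4-methoxybenzyloxy)guaian-8β-yl 3,4-dimethoxybenzoate | COc1ccc(C(=O)O[C@@H]2C[C@](C)(OCc5ccc(OC)cc5)[C@@H]3C[C@H](O)[C@@H](C)[C@H]3C[C@@H]2C(C)C)cc1OC | intermediate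
24 | triethylammonium salt of the 3β-O-[N-(methoxycarbonyl)sulfamoyl] derivative of 23 | COc1ccc(C(=O)O[C@@H]2C[C@](C)(OCc5ccc(OC)cc5)[C@@H]3C[C@H](OS(=O)(=O)[N-]C(=O)OC)[C@@H](C)[C@H]3C[C@@H]2C(C)C)cc1OC.CC[NH+](CC)CC | intermediate
25 | (1αH,5βH,7αH)-10β-(4-methoxybenzyloxy)guai-3-en-8β-yl 3,4-dimethoxybenzoate | COc1ccc(C(=O)O[C@@H]2C[C@](C)(OCc5ccc(OC)cc5)[C@@H]3CC=C(C)[C@H]3C[C@@H]2C(C)C)cc1OC | intermediate
26 | (1αH,5βH,7αH)-3α,4α-epoxy-10β-(4-methoxybenzyloxy)guaian-8β-yl 3,4-dimethoxybenzoate | COc1ccc(C(=O)O[C@@H]2C[C@](C)(OCc5ccc(OC)cc5)[C@@H]3C[C@H]4O[C@@]4(C)[C@H]3C[C@@H]2C(C)C)cc1OC | intermediate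
27 | (1R,3R,4S,5S,7R,8R,10S)-3,4-epoxy-10-hydroxyguaian-8-yl 3,4-dimethoxybenzoate (CNP0304846.1) | COc1ccc(C(=O)O[C@@H]2C[C@](C)(O)[C@@H]3C[C@H]4O[C@@]4(C)[C@H]3C[C@@H]2C(C)C)cc1OC | target

## Step count and least certain steps

Total: 16 steps. Longest linear sequence: 13 steps (1, 2, 3, 5, 8–16).

**Step 8 (key step).** Four things may go wrong.
- Carbene transfer may fail: the β-alkoxy group makes the carbene carbon a weak electrophile, so 16 may decompose before it cyclopropanates a 1,2-disubstituted alkene.
- The push–pull C9=C10 bond may lose its geometry at 90 °C, which would scramble C10.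
- The facial sense may be eroded or reversed if the free diene reacts through its s-trans rotamer; attack anti to the C4 methyl group then ends, after the bond rotation the Cope step needs, on the methyl-bearing face. Because C3 and C4 are erased in steps 14 and 15, the other ligand antipode in step 1 would then supply the matching series.
- The sigmatropic shift may be slow because the C10 methyl group points inward in the boat.

Fallback by known reaction types, setting out from 9 and coming back at 19:
- Rh2(OAc)4-catalysed cyclopropanation of C6=C7 of 9 with ethyl diazoacetate gives, after separation of the isomer with the ester cis to the cyclopentenyl group, the cyclopropane ester F1.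
- i-Bu2AlH at −78 °C gives the cyclopropanecarbaldehyde F2.
- The separately prepared, racemic α-alkoxyalkyl phosphine oxide F3 is lithiated and added to F2 (Horner–Wittig). The β-hydroxy phosphine oxide F4, a diastereomer that eliminates to the E enol ether, is separated.
- Syn elimination with KH gives the cis-divinylcyclopropane F4's product, the enol ether F5, which on warming should rearrange (Cope) to the 8-unsubstituted cycloheptadiene F6.
- Hydroboration of the disubstituted C8=C9 bond with 9-borabicyclo[3.3.1]nonane (boron on C8, remote from the quaternary C10) and oxidative work-up give the 8α-alcohol F7.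
- Dess–Martin oxidation of F7 gives 19.

The facial question at C6=C7 remains in this fallback, and the cyclopropanation needs a separation.

**Step 1.** Enantiocontrol in the conjugate borylation of an α-substituted cyclopentenone may be incomplete, and C2 may not equilibrate fully. Since the C4 methyl centre is the only control element of step 8, either defect would be carried into the antipodal series. Fallback from 1 to 3: the same borylation–oxidation with an achiral bisphosphine gives 3 together with its mirror image, the (2S,3R)-hydroxy ketone F8. Acetylation with vinyl acetate and the lipase of Burkholderia cepacia is expected to convert F8 into the acetate F9 and leave 3, which is separated and taken into step 2.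

**Step 10.** Hydride delivery may occur from the β face if the seven-membered ring places the C10 methyl group, not the ether oxygen, pseudoaxial; the 8α alcohol would then result. Fallback from 19 to 20: the 8α-alcohol F7 obtained from 19 is inverted by a Mitsunobu reaction (4-nitrobenzoic acid, PPh3, diisopropyl azodicarboxylate) to the 8β 4-nitrobenzoate F10, and methanolysis (K2CO3, MeOH) gives 20.

**Step 14.** The elimination may run toward C2 (a cis hydrogen is also present there), or the sulfamate may be displaced. Fallback from 23 to 25: Dess–Martin oxidation gives the C3 ketone F11; Tf2O with 2,6-di-tert-butyl-4-methylpyridine gives the more substituted enol triflate F12; palladium-catalysed formate reduction (Pd(OAc)2, PPh3, Bu3N, HCO2H, DMF, 60 °C) gives 25.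

**Step 15.** Facial selectivity may be poor or reversed, because both faces of the trans-fused cyclopentene carry only hydrogen and the preference rests on torsional effects alone. Fallback from 25 to 26, useful if electrophiles prefer the β face: N-bromosuccinimide in THF/H2O forms the β bromonium ion, water opens it at C4 from the α face to the bromohydrin F13, and K2CO3 in MeOH closes the 3α,4α-epoxide 26.

## Further compounds

F1 | step 8 | ethyl 2-[(4S,5S)-4-(tert-butyldimethylsilyloxy)-5-methylcyclopent-1-en-1-yl]-3-isopropylcyclopropane-1-carboxylate (ester cis to cyclopentenyl, isopropyl trans to both) | CC(C)[C@H]1[C@H](C2=CC[C@H](O[Si](C)(C)C(C)(C)C)[C@H]2C)[C@@H]1C(=O)OCC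
F2 | step 8 | 2-[(4S,5S)-4-(tert-butyldimethylsilyloxy)-5-methylcyclopent-1-en-1-yl]-3-isopropylcyclopropane-1-carbaldehyde (same relative configuration as F1) | CC(C)[C@H]1[C@H](C2=CC[C@H](O[Si](C)(C)C(C)(C)C)[C@H]2C)[C@@H]1C=O
F3 | step 8 | [1-(4-methoxybenzyloxy)ethyl]diphenylphosphine oxide (racemic) | CC(OCc1ccc(OC)cc1)P(=O)(c1ccccc1)c1ccccc1
F4 | step 8 | β-hydroxy phosphine oxide from F2 and F3 (diastereomer that eliminates to the E enol ether) | CC(C)[C@H]1[C@H](C2=CC[C@H](O[Si](C)(C)C(C)(C)C)[C@H]2C)[C@@H]1[C@@H](O)[C@@](C)(OCc1ccc(OC)cc1)P(=O)(c1ccccc1)c1ccccc1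
F5 | step 8 | 1-[(4S,5S)-4-(tert-butyldimethylsilyloxy)-5-methylcyclopent-1-en-1-yl]-3-isopropyl-2-[(E)-2-(4-methoxybenzyloxy)prop-1-enyl]cyclopropane (alkenyl groups cis) | CC(C)[C@H]1[C@H](C2=CC[C@H](O[Si](C)(C)C(C)(C)C)[C@H]2C)[C@@H]1/C=C(\C)OCc1ccc(OC)cc1
F6 | step 8 | (1αH,4βH,7αH)-3β-(tert-butyldimethylsilyloxy)-10β-(4-methoxybenzyloxy)guaia-5,8-diene | C1=C[C@](C)(OCc3ccc(OC)cc3)[C@@H]2C[C@H](O[Si](C)(C)C(C)(C)C)[C@@H](C)C2=C[C@@H]1C(C)C
F7 | step 8 | (1αH,4βH,7αH)-3β-(tert-butyldimethylsilyloxy)-10β-(4-methoxybenzyloxy)guai-5-en-8α-ol | O[C@H]1C[C@](C)(OCc3ccc(OC)cc3)[C@@H]2C[C@H](O[Si](C)(C)C(C)(C)C)[C@@H](C)C2=C[C@@H]1C(C)C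
F8 | step 1 | (2S,3R)-3-hydroxy-2-methylcyclopentan-1-one | O=C1CC[C@@H](O)[C@@H]1C
F9 | step 1 | (1R,2S)-2-methyl-3-oxocyclopentyl acetate | O=C1CC[C@@H](OC(C)=O)[C@@H]1C
F10 | step 10 | (1αH,4βH,7αH)-3β-(tert-butyldimethylsilyloxy)-10β-(4-methoxybenzyloxy)guai-5-en-8β-yl 4-nitrobenzoate | O=C(O[C@@H]1C[C@](C)(OCc3ccc(OC)cc3)[C@@H]2C[C@H](O[Si](C)(C)C(C)(C)C)[C@@H](C)C2=C[C@@H]1C(C)C)c1ccc([N+](=O)[O-])cc1
F11 | step 14 | (1αH,4βH,5βH,7αH)-10β-(4-methoxybenzyloxy)-3-oxoguaian-8β-yl 3,4-dimethoxybenzoate | COc1ccc(C(=O)O[C@@H]2C[C@](C)(OCc5ccc(OC)cc5)[C@@H]3CC(=O)[C@@H](C)[C@H]3C[C@@H]2C(C)C)cc1OC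
F12 | step 14 | (1αH,5βH,7αH)-10β-(4-methoxybenzyloxy)-3-(trifluoromethanesulfonyloxy)guai-3-en-8β-yl 3,4-dimethoxybenzoate | COc1ccc(C(=O)O[C@@H]2C[C@](C)(OCc5ccc(OC)cc5)[C@@H]3CC(OS(=O)(=O)C(F)(F)F)=C(C)[C@H]3C[C@@H]2C(C)C)cc1OC
F13 | step 15 | (1αH,5βH,7αH)-3β-bromo-4α-hydroxy-10β-(4-methoxybenzyloxy)guaian-8β-yl 3,4-dimethoxybenzoate | COc1ccc(C(=O)O[C@@H]2C[C@](C)(OCc5ccc(OC)cc5)[C@@H]3C[C@H](Br)[C@@](C)(O)[C@H]3C[C@@H]2C(C)C)cc1OC
A1 | alternative 1 | guai-3-ene-8,10-diol acetonide (1αH,5βH,7αH; 8β,10β-O-isopropylidene) | CC1(C)O[C@@H]2C[C@](C)(O1)[C@@H]3CC=C(C)[C@H]3C[C@@H]2C(C)C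
A2 | alternative 2 | 8β-(tert-butyldimethylsilyloxy)-7αH-guaia-1(10),4-dien-3-one | CC1=C2C[C@H](C(C)C)[C@H](O[Si](C)(C)C(C)(C)C)CC(C)=C2CC1=O
A3 | alternative 3 | 3β-(tert-butyldimethylsilyloxy)-7β,10β-epoxy-8β-(triethylsilyloxy)-1αH,4βH-guai-5-ene | CC[Si](CC)(CC)O[C@@H]1C[C@@]2(C)[C@@H]3C[C@H](O[Si](C)(C)C(C)(C)C)[C@@H](C)C3=C[C@]1(C(C)C)O2
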